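**Retrosynthetic overview**
- The acid comes from the aryl bromide (Br/Li exchange, CO2). The side chain is cut at C2'–C3' by a B-alkyl Suzuki coupling into a 2-vinylchroman-3-ol and an (E)-alkenyl iodide made by alkyne carboalumination.
- C3–OH comes from CBS reduction of a chroman-3-one. The pyran ring comes from the key step, a one-carbon ring expansion of a 2,2-disubstituted benzofuran-3(2H)-one by aryl 1,2-shift (the TMSCHN2 carbon becomes C4).
- The benzofuranone comes from Parham closure of an α-aryloxy acid. Its quaternary C2 (O, Me, vinyl) is set by Pd-catalysed asymmetric etherification of 4-bromo-2-iodophenol with isoprene monoepoxide.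
- Ring order: the benzene ring is bought in, the five-membered furanone ring is closed first and then expanded to the six-membered ring; the chain is attached afterwards.

Assumption: the (R,R)-DACH-naphthyl Trost ligand is taken to give the (S)-configured tertiary ether in step 2; if the sense proves opposite, the (S,S)-ligand is used and nothing else changes.

Step 1
Reactants: 1 4-bromophenol
Product: 2 4-bromo-2-iodophenol
Conditions: NIS (1.05 equiv), TsOH·H2O (10 mol%), MeCN, 0 °C → rt
Reagents that add atoms: N-iodosuccinimide, O=C1CCC(=O)N1I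
Why: Electrophilic aromatic iodination; the para position is blocked, so the activated ortho position is iodinated once, and no stereocentre is involved.

Step 2
Reactants: 2 4-bromo-2-iodophenol; 3 2-ethenyl-2-methyloxirane (isoprene monoepoxide, racemic, 1.2 equiv)
Product: 4 (2S)-2-(4-bromo-2-iodophenoxy)-2-methylbut-3-en-1-ol
Conditions: Pd2(dba)3·CHCl3 (1.5 mol%), (R,R)-DACH-naphthyl Trost ligand (4.5 mol%), CH2Cl2, rt
Reagents that add atoms: none
Why: Trost palladium-catalysed dynamic kinetic asymmetric allylic etherification of a vinyl epoxide: ionisation of either enantiomer of 3 and fast π–σ–π equilibration on the chiral zerovalent palladium catalyst erase the epoxide configuration, the phenol (hydrogen-bonded to the liberated alkoxide) attacks the tertiary allyl terminus, and the ligand sets C2 as S.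

Step 3
Reactants: 4 (2S)-2-(4-bromo-2-iodophenoxy)-2-methylbut-3-en-1-ol
Product: 6 (2S)-2-(4-bromo-2-iodophenoxy)-2-methylbut-3-enoic acid, via aldehyde 5 (not isolated)
Conditions: TEMPO (20 mol%), PhI(OAc)2 (2.3 equiv), MeCN/H2O 1:1, rt
Reagents that add atoms: water, O
Why: Oxoammonium (TEMPO/PhI(OAc)2) oxidation of the primary alcohol through aldehyde 5 and its hydrate to the acid; the quaternary stereocentre has no α-hydrogen, and the vinyl group and aryl halides are inert.

Step 4
Reactants: 6 (2S)-2-(4-bromo-2-iodophenoxy)-2-methylbut-3-enoic acid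
Product: 10 (2S)-5-bromo-2-ethenyl-2-methyl-1-benzofuran-3(2H)-one, via sodium carboxylate 7 (not isolated), via aryllithium carboxylate 8 (not isolated), via gem-diolate 9 (not isolated)
Conditions: NaH (1.05 equiv), THF, 0 °C; n-BuLi (1.05 equiv), −100 °C → −78 °C; then 1 M HCl
Reagents that add atoms: none
Why: Parham cyclisation: NaH makes carboxylate 7, n-BuLi exchanges iodine (much faster than bromine at −100 °C) to give 8, which adds 5-exo to its own carboxylate to give gem-diolate 9 that cannot react a second time and collapses to the ketone on acidic work-up; C2 is untouched.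

Step 5
Reactants: 10 (2S)-5-bromo-2-ethenyl-2-methyl-1-benzofuran-3(2H)-one
Product: 13 (2S)-6-bromo-2-ethenyl-2-methylchroman-3-one, via C-silyl ketone 11 (not isolated), via enol silane 12 (not isolated)
Conditions: TMSCHN2 (1.5 equiv), Sc(OTf)3 (10 mol%), CH2Cl2, −20 °C → rt; then 1 M HCl, THF, 0 °C
Reagents that add atoms: trimethylsilyldiazomethane, C[Si](C)(C)C=[N+]=[N-]
Why: Proposed new method: Sc(OTf)3-catalysed one-carbon ring expansion of a 2,2-disubstituted benzofuran-3(2H)-one with TMSCHN2, a ketone class on which diazoalkane homologation has not been shown; mechanistic reasoning: the ketone is strained, non-enolisable and activated by its α-oxygen, so the Sc-bound carbonyl takes up the diazo carbon, and as N2 leaves the electron-rich aryl carbon migrates in preference to C2 (quaternary, hindered, inductively deactivated by oxygen) to give C-silyl ketone 11, whose 1,3-silyl shift to enol silane 12 blocks a second insertion before acid releases ketone 13 with C2 untouched; closest known reactions: the Tiffeneau–Demjanov-type Sc(OTf)3/TMSCHN2 homologation of cycloalkanones and the aryl-migrating diazo ring expansions of 1-indanones and isatins.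

Step 6
Reactants: 13 (2S)-6-bromo-2-ethenyl-2-methylchroman-3-one
Product: 15 (2S,3S)-6-bromo-2-ethenyl-2-methylchroman-3-ol, via catechol borate 14 (not isolated)
Conditions: (R)-2-methyl-CBS-oxazaborolidine (20 mol%), catecholborane (1.6 equiv), toluene, −78 °C; then MeOH, aq NaOH
Reagents that add atoms: none
Why: Corey–Bakshi–Shibata reduction: the catalyst differentiates the quaternary C2 (large) from the C4 methylene (small), so the (R)-catalyst gives the 3S alcohol (OH trans to the C2 methyl) under reagent control, catecholborane at −78 °C leaves the vinyl group alone, and work-up cleaves borate 14.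

Step 7
Reactants: 16 5-bromo-2-methylpent-2-ene; 17 lithium acetylide ethylenediamine complex (LiC≡CH·H2NCH2CH2NH2, 1.3 equiv)
Product: 18 6-methylhept-5-en-1-yne
Conditions: DMSO, 10 °C → rt
Reagents that add atoms: none
Why: SN2 alkylation of lithium acetylide by a primary homoallylic bromide in DMSO; no stereocentre is involved.

Step 8
Reactants: 18 6-methylhept-5-en-1-yne
Product: 20 (1E)-1-iodo-2,6-dimethylhepta-1,5-diene, via alkenylalane 19 (not isolated)
Conditions: AlMe3 (2.0 equiv), Cp2ZrCl2 (20 mol%), CH2Cl2, 0 °C → rt; then I2 (1.2 equiv), THF, −30 → 0 °C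
Reagents that add atoms: trimethylaluminium, C[Al](C)C; iodine, II
Why: Negishi zirconium-catalysed carboalumination: syn addition of Me–Al across the terminal alkyne gives (E)-alkenylalane 19 regioselectively and iodinolysis proceeds with retention, which fixes the E trisubstituted alkene.

Step 9
Reactants: 15 (2S,3S)-6-bromo-2-ethenyl-2-methylchroman-3-ol; 20 (1E)-1-iodo-2,6-dimethylhepta-1,5-diene (1.2 equiv)
Product: 22 (2S,3S)-6-bromo-2-[(3E)-4,8-dimethylnona-3,7-dien-1-yl]-2-methylchroman-3-ol, via bis-boryl adduct 21 (not isolated)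
Conditions: 9-BBN (2.5 equiv B–H), THF, 0 °C → rt; then 20, Pd(dppf)Cl2·CH2Cl2 (5 mol%), AsPh3 (10 mol%), Cs2CO3 (3 equiv), DMF/H2O, rt
Reagents that add atoms: none
Why: B-alkyl Suzuki–Miyaura coupling: 9-BBN adds anti-Markovnikov to the vinyl group (one equivalent is taken up by the hydroxyl), and the alkenyl iodide couples with retention of E geometry at room temperature, where the electron-rich aryl bromide does not undergo oxidative addition; no stereocentre is touched.

Step 10
Reactants: 22 (2S,3S)-6-bromo-2-[(3E)-4,8-dimethylnona-3,7-dien-1-yl]-2-methylchroman-3-ol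
Product: 24 (2S,3S)-2-[(3E)-4,8-dimethylnona-3,7-dien-1-yl]-3-hydroxy-2-methylchroman-6-carboxylic acid, via dilithio species 23 (not isolated)
Conditions: t-BuLi (3.2 equiv), THF, −78 °C; CO2 (gas), −78 °C → rt; then 1 M HCl
Reagents that add atoms: carbon dioxide, O=C=O
Why: Bromine–lithium exchange on the lithium alkoxide, then carboxylation of aryllithium 23 with CO2 and acidification; the alkenes, the ether and both stereocentres are inert to these conditions.

**Compound list**
1 | 4-bromophenol | Oc1ccc(Br)cc1 | starting material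
2 | 4-bromo-2-iodophenol | Oc1ccc(Br)cc1I | intermediate
3 | 2-ethenyl-2-methyloxirane (isoprene monoepoxide, racemic) | CC1(C=C)CO1 | starting material
4 | (2S)-2-(4-bromo-2-iodophenoxy)-2-methylbut-3-en-1-ol | C=C[C@@](C)(CO)Oc1ccc(Br)cc1I | intermediate
5 | (2S)-2-(4-bromo-2-iodophenoxy)-2-methylbut-3-enal | C=C[C@@](C)(C=O)Oc1ccc(Br)cc1I | intermediate (not isolated)
6 | (2S)-2-(4-bromo-2-iodophenoxy)-2-methylbut-3-enoic acid | C=C[C@@](C)(C(=O)O)Oc1ccc(Br)cc1I | intermediate
7 | sodium (2S)-2-(4-bromo-2-iodophenoxy)-2-methylbut-3-enoate | C=C[C@@](C)(C(=O)[O-])Oc1ccc(Br)cc1I.[Na+] | intermediate (not isolated)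
8 | sodium (2S)-2-(4-bromo-2-lithiophenoxy)-2-methylbut-3-enoate | C=C[C@@](C)(C(=O)[O-])Oc1ccc(Br)cc1[Li].[Na+] | intermediate (not isolated)
9 | lithium sodium (2S)-5-bromo-2-ethenyl-2-methyl-2H-1-benzofuran-3,3-diolate | C=C[C@]1(C)Oc2ccc(Br)cc2C1([O-])[O-].[Li+].[Na+] | intermediate (not isolated)
10 | (2S)-5-bromo-2-ethenyl-2-methyl-1-benzofuran-3(2H)-one | C=C[C@]1(C)Oc2ccc(Br)cc2C1=O | intermediate
11 | (2S)-6-bromo-2-ethenyl-2-methyl-4-(trimethylsilyl)chroman-3-one (C4 epimers) | C=C[C@]1(C)Oc2ccc(Br)cc2C([Si](C)(C)C)C1=O | intermediate (not isolated)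
12 | {[(2S)-6-bromo-2-ethenyl-2-methyl-2H-chromen-3-yl]oxy}(trimethyl)silane | C=C[C@]1(C)Oc2ccc(Br)cc2C=C1O[Si](C)(C)C | intermediate (not isolated)
13 | (2S)-6-bromo-2-ethenyl-2-methylchroman-3-one | C=C[C@]1(C)Oc2ccc(Br)cc2CC1=O | intermediate
14 | 2-{[(2S,3S)-6-bromo-2-ethenyl-2-methylchroman-3-yl]oxy}-1,3,2-benzodioxaborole | C=C[C@]1(C)Oc2ccc(Br)cc2C[C@@H]1OB1Oc2ccccc2O1 | intermediate (not isolated)
15 | (2S,3S)-6-bromo-2-ethenyl-2-methylchroman-3-ol | C=C[C@]1(C)Oc2ccc(Br)cc2C[C@@H]1O | intermediate
16 | 5-bromo-2-methylpent-2-ene | CC(C)=CCCBr | starting material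
17 | lithium acetylide ethylenediamine complex | [Li+].[C-]#C.NCCN | starting material
18 | 6-methylhept-5-en-1-yne | CC(C)=CCCC#C | intermediate
19 | [(1E)-2,6-dimethylhepta-1,5-dien-1-yl](dimethyl)alumane | C[Al](C)/C=C(\C)CCC=C(C)C | intermediate (not isolated)
20 | (1E)-1-iodo-2,6-dimethylhepta-1,5-diene | I/C=C(\C)CCC=C(C)C | intermediate
21 | 9-{2-[(2S,3S)-3-(9-borabicyclo[3.3.1]nonan-9-yloxy)-6-bromo-2-methylchroman-2-yl]ethyl}-9-borabicyclo[3.3.1]nonane | B1(CC[C@]3(C)Oc4ccc(Br)cc4C[C@@H]3OB3C4CCCC3CCC4)C2CCCC1CCC2 | intermediate (not isolated)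
22 | (2S,3S)-6-bromo-2-[(3E)-4,8-dimethylnona-3,7-dien-1-yl]-2-methylchroman-3-ol | CC(C)=CCC/C(C)=C/CC[C@]1(C)Oc2ccc(Br)cc2C[C@@H]1O | intermediate
23 | lithium (2S,3S)-2-[(3E)-4,8-dimethylnona-3,7-dien-1-yl]-6-lithio-2-methylchroman-3-olate | CC(C)=CCC/C(C)=C/CC[C@]1(C)Oc2ccc([Li])cc2C[C@@H]1[O-].[Li+] | intermediate (not isolated)
24 | (2S,3S)-2-[(3E)-4,8-dimethylnona-3,7-dien-1-yl]-3-hydroxy-2-methylchroman-6-carboxylic acid | CC(C)=CCC/C(C)=C/CC[C@]1(C)Oc2ccc(C(=O)O)cc2C[C@@H]1O | target

**Step count**
Total: 10 steps. Longest linear sequence: 8 steps (steps 1–6, 9, 10); the alkenyl iodide branch is 2 steps (steps 7–8).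

**Three steps most likely to fail**

Step 5 (the proposed new ring expansion). The ortho-alkoxyaryl ketone may add TMSCHN2 slowly, C2 may migrate instead of the aryl carbon (giving a chroman-4-one), or a spiro-epoxide may form. The fallback uses known chemistry, sets out from 10 and comes back at 13. Wittig methylenation (Ph3PCH3Br, KOtBu, THF, 0 °C → rt) gives (2S)-5-bromo-2-ethenyl-2-methyl-3-methylidene-2,3-dihydro-1-benzofuran F1. Koser oxidative rearrangement of this exocyclic aryl alkene (PhI(OH)OTs, 1.05 equiv, MeCN/H2O, rt) then expands the ring by aryl 1,2-shift away from the iodonium-activated CH2, as known for 1-methyleneindane to 2-tetralone, and gives 13. The electron-rich 1,1-disubstituted alkene reacts ahead of the monosubstituted vinyl group.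

Step 2 (asymmetric etherification with the hindered iodophenol). The ortho-iodine may lower branched selectivity or ee, and the zerovalent palladium catalyst may insert into the C–I bond. The fallback sets out from 1 (with 3) and comes back at 10, replacing steps 1–4 by an electrophilic ring closure that needs no iodine. The same Pd/Trost-ligand etherification run on 1 gives (2S)-2-(4-bromophenoxy)-2-methylbut-3-en-1-ol F2. TEMPO/PhI(OAc)2 oxidation gives (2S)-2-(4-bromophenoxy)-2-methylbut-3-enoic acid F3. (COCl)2 with catalytic DMF gives (2S)-2-(4-bromophenoxy)-2-methylbut-3-enoyl chloride F4. Intramolecular Friedel–Crafts acylation ortho to the ether oxygen (AlCl3, CH2Cl2, −20 °C) gives 10. This closure risks decarbonylation of the acylium ion, which is why it is not the main route.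

Step 4 (Parham closure on the carboxylate). Bromine–lithium exchange may compete, 8 may be protonated, or addition to the carboxylate may be slow. The fallback sets out from 4 and comes back at 10. Dess–Martin oxidation of 4 gives aldehyde 5, here isolated. Nozaki–Hiyama–Kishi cyclisation (CrCl2, 4 equiv, NiCl2, 2 mol%, DMF, rt), which engages the aryl iodide but not the bromide and tolerates the aldehyde, gives (2S)-5-bromo-2-ethenyl-2-methyl-2,3-dihydro-1-benzofuran-3-ol F5 as a mixture of C3 epimers. A second Dess–Martin oxidation gives 10.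

**Further compounds**
F1 | step 5 | (2S)-5-bromo-2-ethenyl-2-methyl-3-methylidene-2,3-dihydro-1-benzofuran | C=C[C@]1(C)Oc2ccc(Br)cc2C1=C
F2 | step 2 | (2S)-2-(4-bromophenoxy)-2-methylbut-3-en-1-ol | C=C[C@@](C)(CO)Oc1ccc(Br)cc1
F3 | step 2 | (2S)-2-(4-bromophenoxy)-2-methylbut-3-enoic acid | C=C[C@@](C)(C(=O)O)Oc1ccc(Br)cc1
F4 | step 2 | (2S)-2-(4-bromophenoxy)-2-methylbut-3-enoyl chloride | C=C[C@@](C)(C(=O)Cl)Oc1ccc(Br)cc1
F5 | step 4 | (2S)-5-bromo-2-ethenyl-2-methyl-2,3-dihydro-1-benzofuran-3-ol (C3 epimers) | C=C[C@]1(C)Oc2ccc(Br)cc2C1O
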